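**Strategy.** The route rests on cutting the C2–C3 bond of the docosanoyl chain. C1, C2 and the ester oxygen with its 2-phenylethyl group (the benzene ring is a spectator) are supplied by a malonic half-ester, while C3 to C22 are supplied by an activated C20 acid. In a single operation a magnesium-chelated malonate enolate is C-acylated and decarboxylated, giving the full C22 skeleton as a β-keto ester that already carries the final ester group. The precursor pair is a solid acyl imidazole and an acid-ester of malonic acid. The C3 oxygen is then removed by reduction, dehydration and hydrogenation.

Key step: step 3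

Remark on the chemistry: the target has no stereocentre, so the racemic carbinol centre made in step 4 and the alkene geometry of step 5 are both erased before the end. The acyl imidazole is assumed to be carried into the key step as the crude solid, which still holds the imidazole liberated on its formation. The structures needed no correction: the C20 acyl donor and the two-carbon malonate unit account for all 22 chain carbons.

Step 1
Reactants: 1 eicosanoic acid (arachidic acid)
Product: 2 N-eicosanoylimidazole (1-(1H-imidazol-1-yl)icosan-1-one)
Conditions: CDI (1.05 equiv), THF, 40 °C, 2 h, N2; evaporate, crude solid used directly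
Reagents that add atoms: 1,1'-carbonyldiimidazole (CDI), O=C(n1ccnc1)n1ccnc1
Why: Carboxylic acid activation with CDI (N-acylimidazole formation): the acid adds to CDI, the mixed anhydride loses CO2 and the released imidazole is acylated, and a saturated chain offers no competing site.

Step 2
Reactants: 3 Meldrum's acid; 4 2-phenylethanol
Product: 5 2-phenylethyl hydrogen malonate (3-oxo-3-(2-phenylethoxy)propanoic acid)
Conditions: toluene, 110 °C, 5 h; extraction into aq. NaHCO3, then aq. HCl
Reagents that add atoms: none
Why: Thermal alcoholysis of Meldrum's acid: the alcohol opens the cyclic acylal at one carbonyl and acetone is expelled, so only one ester forms and the second carboxyl is unveiled as the free acid, which the acid–base work-up separates from neutral material.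

Step 3
Reactants: 2 N-eicosanoylimidazole; 5 2-phenylethyl hydrogen malonate
Product: 8 2-phenylethyl 3-oxodocosanoate, via magnesium malonate enolate 6 (not isolated), via acylmalonate magnesium chelate 7 (not isolated)
Conditions: 5 (1.5 equiv), MgCl2 (1.5 equiv), Et3N (3.2 equiv), THF, 20 °C, 2 h; then 2 (1.0 equiv) in warm THF, 20 → 45 °C, 16 h; 1 M HCl, then NaHCO3 wash
Reagents that add atoms: none
Why: This is a decarboxylative Claisen condensation of a magnesium malonate half-ester with an acyl imidazole under soft-enolisation conditions: magnesium bound between the carboxylate and the ester carbonyl of 5 acidifies the methylene enough for Et3N to give enolate 6, whose carbon attacks the acyl carbon of 2 with expulsion of imidazole and forms the C2–C3 bond in chelate 7. Loss of CO2 from 7, in the flask or at the latest on acidification, should deliver 8 as its magnesium enolate, which the HCl quench sets free. No ring is closed and no stereocentre is created, so the selectivities needed are C- over O-acylation and mono- over diacylation. Both should be secured by the metal–substrate pairing: the six-membered magnesium chelate ties up both oxygens and leaves carbon as the nucleophilic site, and after decarboxylation the product rests as a stabilised magnesium β-keto ester enolate that the mild acyl imidazole does not acylate again. The 2-phenylethyl ester should survive because no alkoxide or free alcohol is present, and the excess of 5 is removed in the bicarbonate wash.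

Step 4
Reactants: 8 2-phenylethyl 3-oxodocosanoate
Product: 9 racemic 2-phenylethyl 3-hydroxydocosanoate
Conditions: NaBH4 (0.6 equiv), THF/MeOH (10:1), −10 → 0 °C, 1 h; aq. NH4Cl
Reagents that add atoms: none
Why: Chemoselective borohydride reduction of a ketone beside an ester; the C3 carbinol centre forms without control as the racemate, which is acceptable because step 5 destroys it.

Step 5
Reactants: 9 racemic 2-phenylethyl 3-hydroxydocosanoate
Product: 11 2-phenylethyl (E)-docos-2-enoate, via racemic 3-mesyloxy ester 10 (not isolated)
Conditions: MsCl (1.3 equiv), Et3N (1.5 equiv), CH2Cl2, 0 °C, 30 min; then DBU (2.5 equiv), 0 → 25 °C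
Reagents that add atoms: none
Why: Sulfonylation of the secondary alcohol followed by base-mediated β-elimination of the β-mesyloxy ester (E1cB-type, through the ester enolate) should give the conjugated E-alkene, the atoms of methanesulfonyl chloride entering only 10 and leaving again as methanesulfonate; any Z or 3-ene isomer converges in step 6.

Step 6
Reactants: 11 2-phenylethyl (E)-docos-2-enoate
Product: 12 2-phenylethyl docosanoate (phenylethyl n-docosanoate)
Conditions: H2 (1 atm), 10% Pd/C, EtOAc/THF, 25 °C
Reagents that add atoms: none
Why: Heterogeneous catalytic hydrogenation of a disubstituted conjugated alkene over palladium on carbon; the ester oxygen sits on a homobenzylic carbon, so hydrogenolysis should not occur, and the benzene ring should not be reduced under these mild conditions.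

**Compound list**

1 | eicosanoic acid (arachidic acid) | CCCCCCCCCCCCCCCCCCCC(=O)O | starting material
2 | N-eicosanoylimidazole, 1-(1H-imidazol-1-yl)icosan-1-one | CCCCCCCCCCCCCCCCCCCC(=O)n1ccnc1 | intermediate
3 | Meldrum's acid (2,2-dimethyl-1,3-dioxane-4,6-dione) | CC1(C)OC(=O)CC(=O)O1 | starting material
4 | 2-phenylethanol | OCCc1ccccc1 | starting material
5 | 2-phenylethyl hydrogen malonate | OC(=O)CC(=O)OCCc1ccccc1 | intermediate
6 | magnesium-chelated enolate of 5 (carboxylate and enolate oxygen on the same side of the C=C bond) | [Mg+2].[O-]C(=O)/C=C(\[O-])OCCc1ccccc1 | intermediate (not isolated)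
7 | magnesium chelate of 2-eicosanoylmalonic acid mono(2-phenylethyl) ester (enolate delocalised over three carbonyl groups, so no double-bond geometry is assigned) | [Mg+2].CCCCCCCCCCCCCCCCCCCC(=O)C(C(=O)[O-])=C([O-])OCCc1ccccc1 | intermediate (not isolated)
8 | 2-phenylethyl 3-oxodocosanoate | CCCCCCCCCCCCCCCCCCCC(=O)CC(=O)OCCc1ccccc1 | intermediate
9 | racemic 2-phenylethyl 3-hydroxydocosanoate (C3 unassigned, both enantiomers) | CCCCCCCCCCCCCCCCCCCC(O)CC(=O)OCCc1ccccc1 | intermediate
10 | racemic 2-phenylethyl 3-(methanesulfonyloxy)docosanoate (C3 unassigned, both enantiomers) | CCCCCCCCCCCCCCCCCCCC(CC(=O)OCCc1ccccc1)OS(C)(=O)=O | intermediate (not isolated)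
11 | 2-phenylethyl (E)-docos-2-enoate | CCCCCCCCCCCCCCCCCCC/C=C/C(=O)OCCc1ccccc1 | intermediate
12 | 2-phenylethyl docosanoate | CCCCCCCCCCCCCCCCCCCCCC(=O)OCCc1ccccc1 | target

**Step count.** Total: 6 steps. Longest linear sequence: 5 steps (1 → 2 → 8 → 9 → 11 → 12, steps 1, 3, 4, 5 and 6).

**Steps most likely to fail**

Step 3. The acylation could stall because the C20 acyl imidazole dissolves or reacts slowly, because some acylation goes to oxygen, or because the half-ester decarboxylates before it is acylated. The fallback makes the same C2–C3 bond with Meldrum's acid as the carbon nucleophile. It sets out from 1: coupling with 3 (EDC·HCl, DMAP, CH2Cl2, 0 → 25 °C) should give 5-(1-hydroxyicosylidene)-2,2-dimethyl-1,3-dioxane-4,6-dione F1. Heating F1 with 4 in toluene at 110 °C should open it through the acylketene, with loss of acetone and CO2, and the fallback comes back to the route at 8.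

Step 5. The elimination could remain incomplete, chloride could displace the mesylate, or base could trigger retro-aldol-type cleavage of the β-oxygenated ester. The fallback removes the hydroxyl by a radical path that does not pass through the alkene. It sets out from 9: 1,1'-thiocarbonyldiimidazole (cat. DMAP, CH2Cl2, 25–40 °C) should give racemic 2-phenylethyl 3-[(1H-imidazol-1-ylcarbonothioyl)oxy]docosanoate F2. Bu3SnH and AIBN in toluene at 90 °C (Barton–McCombie deoxygenation) should then replace the C–O bond by C–H, so the fallback comes back to the route at 12 and step 6 is no longer needed.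

Step 4. Hydride could over-reduce the ester to the 1,3-diol, or the ester could exchange with the alcohol co-solvent under the basic borohydride conditions. The fallback removes the ketone without hydride or alkoxide. It sets out from 8: ethane-1,2-dithiol and BF3·OEt2 (CH2Cl2, 0 → 25 °C) should give 2-phenylethyl 2-(2-nonadecyl-1,3-dithiolan-2-yl)acetate F3. Desulfurisation with neutral-washed Raney nickel (Ni) in THF at 50 °C should give the methylene compound, so the fallback comes back to the route at 12 and bypasses steps 5 and 6.

**Further compounds**

F1 | step 3 | 5-(1-hydroxyicosylidene)-2,2-dimethyl-1,3-dioxane-4,6-dione | CCCCCCCCCCCCCCCCCCCC(O)=C1C(=O)OC(C)(C)OC1=O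
F2 | step 5 | racemic 2-phenylethyl 3-[(1H-imidazol-1-ylcarbonothioyl)oxy]docosanoate | CCCCCCCCCCCCCCCCCCCC(CC(=O)OCCc1ccccc1)OC(=S)n1ccnc1
F3 | step 4 | 2-phenylethyl 2-(2-nonadecyl-1,3-dithiolan-2-yl)acetate | CCCCCCCCCCCCCCCCCCCC1(CC(=O)OCCc2ccccc2)SCCS1
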